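**Plan**
1. Retrosynthesis: cut C6–C7 of the 19-membered ring first (pinacol disconnection to a C6,C7-dialdehyde), then the N–C1 amide, then C8=C9 and C2=C3 (Still–Gennari olefinations), C10–C11 and C14–C15 (crotylborations), the C12–O bond (α-oxygenation) and C11–C12 (hydroformylation).
2. Forward: arene 1 → C14/C15 → C11 aldehyde → C12 → C10/C11 → 8Z enoate → aniline 14. Separately the 2Z enynoic acid 18. Amide → dialdehyde → ring closure at C6–C7 → O-methylation → alkyne to 4Z alkene → carbamate → quinone → hydroquinone.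
3. Enabling feature: C6 and C7 are vicinal oxygen-bearing ring carbons, each attached to a π-system (C4–C5 and C8=C9). Opening the ansa ring between them gives two conjugated formyl groups, both reducible by trivalent titanium, once C4=C5 is carried as an alkyne.
4. Stereochemistry: C15/C14 and C11/C10 from an Ipc crotylborane, C12 from an enamine catalyst, C6/C7 in the ring closure (threo rule plus allylic 1,3-strain of the Z-enal). Alkene geometry from two Still–Gennari olefinations and a zinc semi-reduction.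
5. Helpers: the C4–C5 alkyne (removed in step 21) and the arene methyl ethers (removed in steps 23 and 24).

Key step: step 19

Remark: the target is taken exactly as drawn, i.e. the 2Z,4Z,8Z isomer. Atom numbers follow ansamycin usage: C1 is the lactam carbonyl, C15 the benzylic carbon, C16–C21 the arene, with N on C20 and oxygen on C18 and C21.

**Route**

Step 1
Reactants: 1 2-hydroxy-5-methoxy-3-nitrobenzaldehyde
Product: 2 2,5-dimethoxy-3-nitrobenzaldehyde
Conditions: MeI, K2CO3, DMF, rt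
Reagents that add atoms: iodomethane, CI
Why: The phenol between the nitro and formyl groups is acidic enough for K2CO3, and its phenoxide is alkylated by iodomethane (Williamson ether synthesis).

Step 2
Reactants: 2 2,5-dimethoxy-3-nitrobenzaldehyde
Product: 3 (1R,2S)-1-(2,5-dimethoxy-3-nitrophenyl)-2-methylbut-3-en-1-ol
Conditions: (Z)-crotylB(Ipc)2 of the (−)-α-pinene series [made in the flask from cis-but-2-ene, KOt-Bu, n-BuLi, (+)-Ipc2BOMe, BF3·OEt2], THF/Et2O, −78 °C; then NaOH, H2O2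
Reagents that add atoms: (Z)-but-2-enyl(diisopinocampheyl)borane, C/C=C\CB([C@H]1C[C@H]2C[C@@H]([C@@H]1C)C2(C)C)[C@H]1C[C@H]2C[C@@H]([C@@H]1C)C2(C)C
Why: Brown crotylboration through a closed chair transition state should give the syn C14/C15 pair from the Z-crotyl geometry, and the Ipc ligands should direct attack to the aldehyde face that gives 15R and hence 14S.

Step 3
Reactants: 3 (1R,2S)-1-(2,5-dimethoxy-3-nitrophenyl)-2-methylbut-3-en-1-ol
Product: 4 1-[(1R,2S)-1-methoxy-2-methylbut-3-en-1-yl]-2,5-dimethoxy-3-nitrobenzene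
Conditions: NaH, MeI, THF/DMF, 0 °C
Reagents that add atoms: iodomethane, CI
Why: Williamson etherification of the benzylic alkoxide installs the C15 methyl ether without touching either stereocentre.

Step 4
Reactants: 4 1-[(1R,2S)-1-methoxy-2-methylbut-3-en-1-yl]-2,5-dimethoxy-3-nitrobenzene
Product: 5 (4S,5R)-5-(2,5-dimethoxy-3-nitrophenyl)-5-methoxy-4-methylpentanal
Conditions: Rh(acac)(CO)2 (1 mol %), BIPHEPHOS (2 mol %), CO/H2 (1:1, 5 bar), toluene, 60 °C
Reagents that add atoms: carbon monoxide, [C-]#[O+]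
Why: Rhodium-catalysed hydroformylation with a wide-bite-angle bisphosphite should place the formyl group on the terminal carbon of the allylically branched alkene, which adds C11 and makes C12 and C13 methylenes.

Step 5
Reactants: 5 (4S,5R)-5-(2,5-dimethoxy-3-nitrophenyl)-5-methoxy-4-methylpentanal
Product: 6 (2S,4S,5R)-5-(2,5-dimethoxy-3-nitrophenyl)-5-methoxy-4-methyl-1-oxopentan-2-yl benzoate
Conditions: (S)-2-(triphenylmethyl)pyrrolidine (10 mol %), dibenzoyl peroxide, hydroquinone (10 mol %), THF, 0 °C; short silica plug, used at once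
Reagents that add atoms: dibenzoyl peroxide, O=C(OOC(=O)c1ccccc1)c1ccccc1
Why: Enamine-catalysed α-benzoyloxylation: the trityl group shields one face of the E-enamine, so the peroxide oxygen should arrive on the other face and set C12 as S.

Step 6
Reactants: 6 (2S,4S,5R)-5-(2,5-dimethoxy-3-nitrophenyl)-5-methoxy-4-methyl-1-oxopentan-2-yl benzoate
Product: 8 (3S,4R,5S,7S,8R)-8-(2,5-dimethoxy-3-nitrophenyl)-8-methoxy-3,7-dimethyloct-1-ene-4,5-diol, via hydroxy benzoate 7 (not isolated)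
Conditions: (Z)-crotylB(Ipc)2 of the (−)-α-pinene series (made as in step 2), THF/Et2O, −78 °C; then 3 M NaOH, 30% H2O2, 0 °C → rt
Reagents that add atoms: (Z)-but-2-enyl(diisopinocampheyl)borane, C/C=C\CB([C@H]1C[C@H]2C[C@@H]([C@@H]1C)C2(C)C)[C@H]1C[C@H]2C[C@@H]([C@@H]1C)C2(C)C
Why: A second Brown crotylboration, matched with the Felkin–Anh (Cornforth) preference of the α-acyloxy aldehyde, should set C11 (R) anti to C12 and C10 (S) syn to C11, and the alkaline peroxide work-up should also saponify the benzoate.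

Step 7
Reactants: 8 (3S,4R,5S,7S,8R)-8-(2,5-dimethoxy-3-nitrophenyl)-8-methoxy-3,7-dimethyloct-1-ene-4,5-diol
Product: 9 1-[(1R,2S,4S,5R,6S)-1,4,5-trimethoxy-2,6-dimethyloct-7-en-1-yl]-2,5-dimethoxy-3-nitrobenzene
Conditions: NaH, MeI, THF/DMF, 0 °C → rt
Reagents that add atoms: iodomethane, CI
Why: Double Williamson etherification converts both secondary hydroxyls into the C11 and C12 methyl ethers.

Step 8
Reactants: 9 1-[(1R,2S,4S,5R,6S)-1,4,5-trimethoxy-2,6-dimethyloct-7-en-1-yl]-2,5-dimethoxy-3-nitrobenzene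
Product: 10 (2R,3R,4S,6S,7R)-7-(2,5-dimethoxy-3-nitrophenyl)-3,4,7-trimethoxy-2,6-dimethylheptanal
Conditions: O3, CH2Cl2/MeOH, −78 °C; then PPh3
Reagents that add atoms: ozone, [O-][O+]=O
Why: Ozonolysis with reductive work-up cleaves the only alkene to the α-methyl aldehyde, which is used at once to avoid epimerisation at C10.

Step 9
Reactants: 10 (2R,3R,4S,6S,7R)-7-(2,5-dimethoxy-3-nitrophenyl)-3,4,7-trimethoxy-2,6-dimethylheptanal
Product: 11 methyl (2Z,4S,5R,6S,8S,9R)-9-(2,5-dimethoxy-3-nitrophenyl)-5,6,9-trimethoxy-2,4,8-trimethylnon-2-enoate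
Conditions: (CF3CH2O)2P(O)CH(CH3)CO2Me, KN(SiMe3)2, 18-crown-6, THF, −78 °C
Reagents that add atoms: methyl 2-[bis(2,2,2-trifluoroethoxy)phosphoryl]propanoate, COC(=O)C(C)P(=O)(OCC(F)(F)F)OCC(F)(F)F
Why: Still–Gennari olefination: the electron-poor phosphonate eliminates under kinetic control and should give the Z-trisubstituted enoate, i.e. the 8Z alkene with C7 cis to C10.

Step 10
Reactants: 11 methyl (2Z,4S,5R,6S,8S,9R)-9-(2,5-dimethoxy-3-nitrophenyl)-5,6,9-trimethoxy-2,4,8-trimethylnon-2-enoate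
Product: 12 (2Z,4S,5R,6S,8S,9R)-9-(2,5-dimethoxy-3-nitrophenyl)-5,6,9-trimethoxy-2,4,8-trimethylnon-2-en-1-ol
Conditions: i-Bu2AlH, CH2Cl2, −78 °C; Rochelle salt work-up
Reagents that add atoms: none
Why: DIBAL reduction of the conjugated ester to the allylic alcohol at low temperature should leave the nitroarene and the alkene geometry untouched.

Step 11
Reactants: 12 (2Z,4S,5R,6S,8S,9R)-9-(2,5-dimethoxy-3-nitrophenyl)-5,6,9-trimethoxy-2,4,8-trimethylnon-2-en-1-ol
Product: 13 tert-butyl(dimethyl)silyl ether of 12 at C7–O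
Conditions: TBSCl, imidazole, CH2Cl2, 0 °C → rt
Reagents that add atoms: tert-butyl(chloro)dimethylsilane, CC(C)(C)[Si](C)(C)Cl
Why: Silylation of the primary allylic alcohol protects C7–OH through the nitro reduction and the N-acylation.

Step 12
Reactants: 13 tert-butyl(dimethyl)silyl ether of 12
Product: 14 3-[(1R,2S,4S,5R,6S,7Z)-9-{[tert-butyl(dimethyl)silyl]oxy}-1,4,5-trimethoxy-2,6,8-trimethylnon-7-en-1-yl]-2,5-dimethoxyaniline
Conditions: Zn dust, NH4Cl, MeOH/H2O, rt
Reagents that add atoms: none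
Why: Dissolving-metal reduction of the nitroarene with zinc in buffered aqueous methanol should give the aniline without affecting the alkene, the silyl ether or the benzylic ether.

Step 13
Reactants: 15 tert-butyl(dimethyl)(prop-2-yn-1-yloxy)silane
Product: 16 4-{[tert-butyl(dimethyl)silyl]oxy}but-2-ynal
Conditions: n-BuLi, THF, −78 °C; DMF; inverse quench into 10% aq. KH2PO4
Reagents that add atoms: N,N-dimethylformamide, CN(C)C=O
Why: Formylation of the lithium acetylide with DMF, with inverse quench into phosphate buffer so that the hemiaminal collapses to the ynal without base-induced decomposition.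

Step 14
Reactants: 16 4-{[tert-butyl(dimethyl)silyl]oxy}but-2-ynal
Product: 17 methyl (2Z)-6-{[tert-butyl(dimethyl)silyl]oxy}-2-methylhex-2-en-4-ynoate
Conditions: (CF3CH2O)2P(O)CH(CH3)CO2Me, KN(SiMe3)2, 18-crown-6, THF, −78 °C
Reagents that add atoms: methyl 2-[bis(2,2,2-trifluoroethoxy)phosphoryl]propanoate, COC(=O)C(C)P(=O)(OCC(F)(F)F)OCC(F)(F)F
Why: Still–Gennari olefination of the ynal should give the 2Z enynoate (ester cis to C4), with the alkyne held as the precursor of the 4Z alkene.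

Step 15
Reactants: 17 methyl (2Z)-6-{[tert-butyl(dimethyl)silyl]oxy}-2-methylhex-2-en-4-ynoate
Product: 18 (2Z)-6-{[tert-butyl(dimethyl)silyl]oxy}-2-methylhex-2-en-4-ynoic acid
Conditions: LiOH, THF/MeOH/H2O, 0 °C → rt; then 1 M HCl to pH 3
Reagents that add atoms: lithium hydroxide, [Li+].[OH-]
Why: Saponification of the methyl ester under mild conditions that should spare the silyl ether and the Z geometry.

Step 16
Reactants: 18 (2Z)-6-{[tert-butyl(dimethyl)silyl]oxy}-2-methylhex-2-en-4-ynoic acid; 14 the aniline from step 12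
Product: 20 anilide of 18 with 14 (N–C1 amide; C6–OTBS and C7–OTBS; 2Z,8Z), via acid chloride 19 (not isolated)
Conditions: 1-chloro-N,N,2-trimethylprop-1-en-1-amine, CH2Cl2, 0 °C; then 14, pyridine, 0 °C → rt
Reagents that add atoms: none
Why: Amide formation through the acid chloride, made under neutral conditions with the chloroenamine so that the Z-enynoic acid is not isomerised, followed by N-acylation of the aniline.

Step 17
Reactants: 20 bis-silyl anilide
Product: 21 diol anilide (C6–OH propargylic, C7–OH allylic; 2Z,8Z)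
Conditions: HF·pyridine, pyridine/THF, 0 °C → rt
Reagents that add atoms: none
Why: Fluoride-mediated desilylation removes both primary silyl ethers under buffered conditions that should not induce cyclisation of the enynamide.

Step 18
Reactants: 21 diol anilide
Product: 22 dialdehyde anilide (C6 ynal and C7 Z-enal)
Conditions: Dess–Martin periodinane (2.5 equiv), NaHCO3, CH2Cl2, 0 °C; filtered and used at once
Reagents that add atoms: none
Why: Dess–Martin oxidation of the propargylic and the allylic alcohol under buffered, non-basic conditions should give both conjugated aldehydes without Z to E isomerisation.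

Step 19
Reactants: 22 dialdehyde anilide
Product: 23 macrocyclic syn-diol: 19-membered lactam with C4–C5 alkyne, 6S,7S-diol, 2Z,8Z, arene as 18,21-dimethyl ether
Conditions: Cp2TiCl2 (3 equiv), Zn dust, THF, rt (gives Cp2TiCl); MgBr2·OEt2; 22 added by syringe pump to about 1 mM, −20 °C; then 1 M HCl, 0 °C
Reagents that add atoms: none
Why: Cp2TiCl (trivalent titanium) transfers one electron to each conjugated aldehyde, the only groups of 22 within its reducing power, and the two titanoxy radicals (allylic at C7, propargylic at C6), held in a halide- and magnesium-bridged dinuclear array, join carbon to carbon; acid then releases the diol. The closest known reactions are the threo-selective pinacol coupling of aromatic and α,β-unsaturated aldehydes with Cp2TiCl and the low-valent-metal pinacol ring closures of dialdehydes, including bis-ynals, to cyclic diols. The 19-membered ring is closed by head-to-head recombination of the two ketyl carbons (a reductive ring closure of an ω-dialdehyde, not an addition to a π bond), kept intramolecular by slow addition at high dilution. The syn (threo) C6/C7 relationship should follow from the bridged bis-ketyl, in which the two carbon substituents lie anti; the 7S sense should follow from allylic 1,3-strain in the Z-enal, where C10–H eclipses the formyl group and bonding occurs on the face of the C10 methyl and not on that of C11, and 6S is then fixed by the threo rule. The step needs chemoselectivity for the two formyl groups over the enynamide, bonding at the carbonyl carbons and not at C4 or C9 (both blocked by substituents), and retention of the 2Z and 8Z geometry, which low temperature and fast intramolecular coupling are meant to secure.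

Step 20
Reactants: 23 macrocyclic syn-diol
Product: 24 C6 methyl ether of 23 (6S-OMe, 7S-OH, alkyne retained)
Conditions: Me3OBF4 (1.1 equiv), 1,8-bis(dimethylamino)naphthalene, 4 Å sieves, CH2Cl2, −20 → 0 °C
Reagents that add atoms: trimethyloxonium tetrafluoroborate, C[O+](C)C.F[B-](F)(F)F
Why: Meerwein methylation under neutral conditions should occur at the unhindered propargylic C6 hydroxyl and not at the C7 hydroxyl, which is shielded by the C8 methyl group and the cis C10 branch.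

Step 21
Reactants: 24 C6 methyl ether
Product: 25 macrocyclic (2Z,4Z)-dienamide with 6S-OMe and 7S-OH
Conditions: Zn dust activated with Cu(OAc)2 then AgNO3, MeOH/H2O (1:1), 35 °C
Reagents that add atoms: none
Why: Semi-reduction of the conjugated alkyne on activated zinc in protic medium delivers both hydrogens cis and should give the 4Z alkene without touching the other alkenes.

Step 22
Reactants: 25 macrocyclic dienamide alcohol
Product: 27 C7 carbamate (18,21-di-O-methyl ether of the target), via N-trichloroacetyl carbamate 26 (not isolated)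
Conditions: Cl3CC(O)NCO, CH2Cl2, 0 °C; then K2CO3 (cat.), MeOH, rt
Reagents that add atoms: trichloroacetyl isocyanate, O=C=NC(=O)C(Cl)(Cl)Cl
Why: Carbamoylation: the C7 hydroxyl adds to the acyl isocyanate, and mild methanolysis removes the trichloroacetyl group to leave the primary carbamate.

Step 23
Reactants: 27 C7 carbamate
Product: 28 para-quinone (C18 and C21 carbonyls), otherwise as the target
Conditions: (NH4)2Ce(NO3)6 (2.5 equiv), MeCN/H2O, 0 °C
Reagents that add atoms: water, O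
Why: Oxidative demethylation of the para-dimethoxyarene by two one-electron oxidations with tetravalent cerium and attack of water should give the para-quinone.

Step 24
Reactants: 28 para-quinone
Product: 29 target hydroquinone (CNP0109452.1)
Conditions: Na2S2O4, EtOAc/H2O, rt, under argon
Reagents that add atoms: none
Why: Two-electron reduction of the quinone by dithionite should give the hydroquinone, which is handled under inert gas to prevent re-oxidation.

**Compound list**
1 | 2-hydroxy-5-methoxy-3-nitrobenzaldehyde | O=Cc1cc(OC)cc([N+](=O)[O-])c1O | starting material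
2 | 2,5-dimethoxy-3-nitrobenzaldehyde | O=Cc1cc(OC)cc([N+](=O)[O-])c1OC | intermediate
3 | (1R,2S)-1-(2,5-dimethoxy-3-nitrophenyl)-2-methylbut-3-en-1-ol | C=C[C@H](C)[C@@H](O)c1cc(OC)cc([N+](=O)[O-])c1OC | intermediate
4 | 1-[(1R,2S)-1-methoxy-2-methylbut-3-en-1-yl]-2,5-dimethoxy-3-nitrobenzene | C=C[C@H](C)[C@@H](OC)c1cc(OC)cc([N+](=O)[O-])c1OC | intermediate
5 | (4S,5R)-5-(2,5-dimethoxy-3-nitrophenyl)-5-methoxy-4-methylpentanal | O=CCC[C@H](C)[C@@H](OC)c1cc(OC)cc([N+](=O)[O-])c1OC | intermediate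
6 | (2S,4S,5R)-5-(2,5-dimethoxy-3-nitrophenyl)-5-methoxy-4-methyl-1-oxopentan-2-yl benzoate | O=C[C@@H](OC(=O)c1ccccc1)C[C@H](C)[C@@H](OC)c1cc(OC)cc([N+](=O)[O-])c1OC | intermediate
7 | (3S,4R,5S,7S,8R)-8-(2,5-dimethoxy-3-nitrophenyl)-4-hydroxy-8-methoxy-3,7-dimethyloct-1-en-5-yl benzoate | C=C[C@H](C)[C@@H](O)[C@@H](OC(=O)c1ccccc1)C[C@H](C)[C@@H](OC)c1cc(OC)cc([N+](=O)[O-])c1OC | intermediate
8 | (3S,4R,5S,7S,8R)-8-(2,5-dimethoxy-3-nitrophenyl)-8-methoxy-3,7-dimethyloct-1-ene-4,5-diol | C=C[C@H](C)[C@@H](O)[C@@H](O)C[C@H](C)[C@@H](OC)c1cc(OC)cc([N+](=O)[O-])c1OC | intermediate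
9 | 1-[(1R,2S,4S,5R,6S)-1,4,5-trimethoxy-2,6-dimethyloct-7-en-1-yl]-2,5-dimethoxy-3-nitrobenzene | C=C[C@H](C)[C@@H](OC)[C@@H](OC)C[C@H](C)[C@@H](OC)c1cc(OC)cc([N+](=O)[O-])c1OC | intermediate
10 | (2R,3R,4S,6S,7R)-7-(2,5-dimethoxy-3-nitrophenyl)-3,4,7-trimethoxy-2,6-dimethylheptanal | O=C[C@H](C)[C@@H](OC)[C@@H](OC)C[C@H](C)[C@@H](OC)c1cc(OC)cc([N+](=O)[O-])c1OC | intermediate
11 | methyl (2Z,4S,5R,6S,8S,9R)-9-(2,5-dimethoxy-3-nitrophenyl)-5,6,9-trimethoxy-2,4,8-trimethylnon-2-enoate | COC(=O)/C(C)=C\[C@H](C)[C@@H](OC)[C@@H](OC)C[C@H](C)[C@@H](OC)c1cc(OC)cc([N+](=O)[O-])c1OC | intermediate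
12 | (2Z,4S,5R,6S,8S,9R)-9-(2,5-dimethoxy-3-nitrophenyl)-5,6,9-trimethoxy-2,4,8-trimethylnon-2-en-1-ol | OC/C(C)=C\[C@H](C)[C@@H](OC)[C@@H](OC)C[C@H](C)[C@@H](OC)c1cc(OC)cc([N+](=O)[O-])c1OC | intermediate
13 | tert-butyl(dimethyl)silyl ether of 12 (C7–OTBS, nitroarene) | CC(C)(C)[Si](C)(C)OC/C(C)=C\[C@H](C)[C@@H](OC)[C@@H](OC)C[C@H](C)[C@@H](OC)c1cc(OC)cc([N+](=O)[O-])c1OC | intermediate
14 | 3-[(1R,2S,4S,5R,6S,7Z)-9-{[tert-butyl(dimethyl)silyl]oxy}-1,4,5-trimethoxy-2,6,8-trimethylnon-7-en-1-yl]-2,5-dimethoxyaniline | CC(C)(C)[Si](C)(C)OC/C(C)=C\[C@H](C)[C@@H](OC)[C@@H](OC)C[C@H](C)[C@@H](OC)c1cc(OC)cc(N)c1OC | intermediate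
15 | tert-butyl(dimethyl)(prop-2-yn-1-yloxy)silane | C#CCO[Si](C)(C)C(C)(C)C | starting material
16 | 4-{[tert-butyl(dimethyl)silyl]oxy}but-2-ynal | O=CC#CCO[Si](C)(C)C(C)(C)C | intermediate
17 | methyl (2Z)-6-{[tert-butyl(dimethyl)silyl]oxy}-2-methylhex-2-en-4-ynoate | COC(=O)/C(C)=C\C#CCO[Si](C)(C)C(C)(C)C | intermediate
18 | (2Z)-6-{[tert-butyl(dimethyl)silyl]oxy}-2-methylhex-2-en-4-ynoic acid | OC(=O)/C(C)=C\C#CCO[Si](C)(C)C(C)(C)C | intermediate
19 | (2Z)-6-{[tert-butyl(dimethyl)silyl]oxy}-2-methylhex-2-en-4-ynoyl chloride | ClC(=O)/C(C)=C\C#CCO[Si](C)(C)C(C)(C)C | intermediate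
20 | anilide of 18 with 14 (C6–OTBS, C7–OTBS; 2Z,8Z) | CC(C)(C)[Si](C)(C)OC/C(C)=C\[C@H](C)[C@@H](OC)[C@@H](OC)C[C@H](C)[C@@H](OC)c1cc(OC)cc(NC(=O)/C(C)=C\C#CCO[Si](C)(C)C(C)(C)C)c1OC | intermediate
21 | diol anilide (C6–OH, C7–OH; 2Z,8Z) | OC/C(C)=C\[C@H](C)[C@@H](OC)[C@@H](OC)C[C@H](C)[C@@H](OC)c1cc(OC)cc(NC(=O)/C(C)=C\C#CCO)c1OC | intermediate
22 | dialdehyde anilide (C6 ynal, C7 Z-enal) | O=C/C(C)=C\[C@H](C)[C@@H](OC)[C@@H](OC)C[C@H](C)[C@@H](OC)c1cc(OC)cc(NC(=O)/C(C)=C\C#CC=O)c1OC | intermediate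
23 | macrocyclic syn-diol (19-membered lactam, C4–C5 alkyne, 6S,7S-diol, 2Z,8Z, 10S,11R,12S,14S,15R, 18,21-di-OMe) | CO[C@H]1[C@@H](OC)C[C@H](C)[C@@H](OC)c2cc(OC)cc(c2OC)NC(=O)/C(C)=C\C#C[C@H](O)[C@@H](O)/C(C)=C\[C@@H]1C | intermediate
24 | C6 methyl ether of 23 (6S-OMe, 7S-OH, alkyne) | CO[C@H]1[C@@H](OC)C[C@H](C)[C@@H](OC)c2cc(OC)cc(c2OC)NC(=O)/C(C)=C\C#C[C@H](OC)[C@@H](O)/C(C)=C\[C@@H]1C | intermediate
25 | macrocyclic (2Z,4Z,8Z)-lactam with 6S-OMe and 7S-OH (18,21-di-OMe) | CO[C@H]1[C@@H](OC)C[C@H](C)[C@@H](OC)c2cc(OC)cc(c2OC)NC(=O)/C(C)=C\C=C/[C@H](OC)[C@@H](O)/C(C)=C\[C@@H]1C | intermediate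
26 | N-trichloroacetyl carbamate of 25 at C7–O | CO[C@H]1[C@@H](OC)C[C@H](C)[C@@H](OC)c2cc(OC)cc(c2OC)NC(=O)/C(C)=C\C=C/[C@H](OC)[C@@H](OC(=O)NC(=O)C(Cl)(Cl)Cl)/C(C)=C\[C@@H]1C | intermediate
27 | C7 carbamate, 18,21-di-O-methyl ether of the target | CO[C@H]1[C@@H](OC)C[C@H](C)[C@@H](OC)c2cc(OC)cc(c2OC)NC(=O)/C(C)=C\C=C/[C@H](OC)[C@@H](OC(N)=O)/C(C)=C\[C@@H]1C | intermediate
28 | para-quinone corresponding to the target (C18, C21 carbonyls) | CO[C@H]1[C@@H](OC)C[C@H](C)[C@@H](OC)C2=CC(=O)C=C(C2=O)NC(=O)/C(C)=C\C=C/[C@H](OC)[C@@H](OC(N)=O)/C(C)=C\[C@@H]1C | intermediate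
29 | CNP0109452.1, (2Z,4Z,8Z)-hydroquinone macrolactam, 6S,7S,10S,11R,12S,14S,15R | CO[C@H]1[C@@H](OC)C[C@H](C)[C@@H](OC)c2cc(O)cc(c2O)NC(=O)/C(C)=C\C=C/[C@H](OC)[C@@H](OC(N)=O)/C(C)=C\[C@@H]1C | target

**Count**
Total steps: 24. Longest linear sequence: 21 (steps 1–12 and 16–24).

**Steps most likely to fail**

1. Step 19 (with the dialdehyde of step 18). Oligomerisation may compete with ring closure. The 8Z geometry may scramble through the delocalised titanoxy-allyl radical. The anilide N–H may add to the ynal, or bonding may occur at the allenyl terminus. Facial control at C7 by allylic strain may be too weak.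
Fallback, from 12 back to 25: the C6–C7 bond is made between two molecules under reagent control and the ring is closed at the amide. Alcohol 12 is oxidised with Dess–Martin periodinane to the Z-enal F1. Brown (Z)-γ-methoxyallylboration, with the Ipc2B reagent of the (−)-α-pinene series made from allyl methyl ether, s-BuLi, (+)-Ipc2BOMe and BF3·OEt2, should give the syn methoxy alcohol F2. Silylation (TBSOTf, 2,6-lutidine) gives the silyl ether F3. Selective cleavage of the terminal vinyl group (OsO4 cat., N-methylmorpholine N-oxide; then NaIO4) gives the α-methoxy aldehyde F4. Still–Gennari olefination with methyl [bis(2,2,2-trifluoroethoxy)phosphoryl]acetate gives the Z-enoate F5. Reduction with i-Bu2AlH gives the allylic alcohol F6, and MnO2 gives the Z-enal F7. A second Still–Gennari olefination with the phosphonopropionate of step 9 gives the (2Z,4Z)-dienoate F8. Zn/NH4Cl gives the amino ester F9, and LiOH gives the seco amino acid F10. Macrolactamisation (BOP-Cl, i-Pr2NEt, toluene, high dilution) gives the silylated macrolactam F11, and HF·pyridine returns the route at 25.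

2. Step 20. The two secondary hydroxyls may not be discriminated well enough, the diol may be methylated twice, or the lactam oxygen may be alkylated.
Fallback, from 23 back to 27: the carbamate is placed first and the single remaining hydroxyl is methylated afterwards. Diol 23 is closed with 1,1'-carbonyldiimidazole to the cyclic carbonate F12. Ammonia in MeOH should open it with loss of the more acidic propargylic alkoxide to give the C7 carbamate C6 alcohol F13. Me3OBF4 with 1,8-bis(dimethylamino)naphthalene then gives the methyl ether F14, and semi-reduction with activated zinc as in step 21 joins the route at 27.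

3. Step 4. The nitro group may be reduced under syngas, the alkene may isomerise, or branched aldehyde may form.
Fallback, from 4 back to 5: cross-metathesis of 4 with crotonaldehyde (second-generation Hoveyda–Grubbs catalyst, CH2Cl2, 40 °C) gives the E-enal F15, and conjugate reduction with [(Ph3P)CuH]6 in toluene returns the route at 5.

**Further compounds**
F1 | step 19 | (2Z,4S,5R,6S,8S,9R)-9-(2,5-dimethoxy-3-nitrophenyl)-5,6,9-trimethoxy-2,4,8-trimethylnon-2-enal | O=C/C(C)=C\[C@H](C)[C@@H](OC)[C@@H](OC)C[C@H](C)[C@@H](OC)c1cc(OC)cc([N+](=O)[O-])c1OC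
F2 | step 19 | syn methoxy alcohol (6S-OMe, 7S-OH, terminal vinyl at C5, 8Z, nitroarene) | C=C[C@H](OC)[C@@H](O)/C(C)=C\[C@H](C)[C@@H](OC)[C@@H](OC)C[C@H](C)[C@@H](OC)c1cc(OC)cc([N+](=O)[O-])c1OC
F3 | step 19 | C7 tert-butyl(dimethyl)silyl ether of F2 | C=C[C@H](OC)[C@@H](O[Si](C)(C)C(C)(C)C)/C(C)=C\[C@H](C)[C@@H](OC)[C@@H](OC)C[C@H](C)[C@@H](OC)c1cc(OC)cc([N+](=O)[O-])c1OC
F4 | step 19 | C5 aldehyde (6-OMe, 7-OTBS, 8Z, nitroarene) | O=C[C@H](OC)[C@@H](O[Si](C)(C)C(C)(C)C)/C(C)=C\[C@H](C)[C@@H](OC)[C@@H](OC)C[C@H](C)[C@@H](OC)c1cc(OC)cc([N+](=O)[O-])c1OC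
F5 | step 19 | methyl (4Z)-enoate with C3 as ester carbon (6-OMe, 7-OTBS, 8Z, nitroarene) | COC(=O)/C=C\[C@H](OC)[C@@H](O[Si](C)(C)C(C)(C)C)/C(C)=C\[C@H](C)[C@@H](OC)[C@@H](OC)C[C@H](C)[C@@H](OC)c1cc(OC)cc([N+](=O)[O-])c1OC
F6 | step 19 | (4Z)-allylic alcohol at C3 (6-OMe, 7-OTBS, 8Z, nitroarene) | OC/C=C\[C@H](OC)[C@@H](O[Si](C)(C)C(C)(C)C)/C(C)=C\[C@H](C)[C@@H](OC)[C@@H](OC)C[C@H](C)[C@@H](OC)c1cc(OC)cc([N+](=O)[O-])c1OC
F7 | step 19 | (4Z)-enal with C3 formyl (6-OMe, 7-OTBS, 8Z, nitroarene) | O=C/C=C\[C@H](OC)[C@@H](O[Si](C)(C)C(C)(C)C)/C(C)=C\[C@H](C)[C@@H](OC)[C@@H](OC)C[C@H](C)[C@@H](OC)c1cc(OC)cc([N+](=O)[O-])c1OC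
F8 | step 19 | methyl (2Z,4Z,8Z)-seco dienoate (6-OMe, 7-OTBS, nitroarene) | COC(=O)/C(C)=C\C=C/[C@H](OC)[C@@H](O[Si](C)(C)C(C)(C)C)/C(C)=C\[C@H](C)[C@@H](OC)[C@@H](OC)C[C@H](C)[C@@H](OC)c1cc(OC)cc([N+](=O)[O-])c1OC
F9 | step 19 | methyl (2Z,4Z,8Z)-seco dienoate with free aniline (6-OMe, 7-OTBS) | COC(=O)/C(C)=C\C=C/[C@H](OC)[C@@H](O[Si](C)(C)C(C)(C)C)/C(C)=C\[C@H](C)[C@@H](OC)[C@@H](OC)C[C@H](C)[C@@H](OC)c1cc(OC)cc(N)c1OC
F10 | step 19 | (2Z,4Z,8Z)-seco amino acid (6-OMe, 7-OTBS) | OC(=O)/C(C)=C\C=C/[C@H](OC)[C@@H](O[Si](C)(C)C(C)(C)C)/C(C)=C\[C@H](C)[C@@H](OC)[C@@H](OC)C[C@H](C)[C@@H](OC)c1cc(OC)cc(N)c1OC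
F11 | step 19 | C7 tert-butyl(dimethyl)silyl ether of 25 | CO[C@H]1[C@@H](OC)C[C@H](C)[C@@H](OC)c2cc(OC)cc(c2OC)NC(=O)/C(C)=C\C=C/[C@H](OC)[C@@H](O[Si](C)(C)C(C)(C)C)/C(C)=C\[C@@H]1C
F12 | step 20 | cyclic 6,7-carbonate of 23 | CO[C@H]1[C@@H](OC)C[C@H](C)[C@@H](OC)c2cc(OC)cc(c2OC)NC(=O)/C(C)=C\C#C[C@@H]3OC(=O)O[C@H]3/C(C)=C\[C@@H]1C
F13 | step 20 | C7 carbamate C6 alcohol (alkyne retained) | CO[C@H]1[C@@H](OC)C[C@H](C)[C@@H](OC)c2cc(OC)cc(c2OC)NC(=O)/C(C)=C\C#C[C@H](O)[C@@H](OC(N)=O)/C(C)=C\[C@@H]1C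
F14 | step 20 | C7 carbamate C6 methyl ether (alkyne retained) | CO[C@H]1[C@@H](OC)C[C@H](C)[C@@H](OC)c2cc(OC)cc(c2OC)NC(=O)/C(C)=C\C#C[C@H](OC)[C@@H](OC(N)=O)/C(C)=C\[C@@H]1C
F15 | step 4 | (2E,4S,5R)-5-(2,5-dimethoxy-3-nitrophenyl)-5-methoxy-4-methylpent-2-enal | O=C/C=C/[C@H](C)[C@@H](OC)c1cc(OC)cc([N+](=O)[O-])c1OC
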